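## Analysis of the target

The target is a tridepside. Three benzene rings, each a 2,4-dioxygenated 6-methylbenzoyl (orsellinate) unit, are joined head to tail by two aryl ester bonds: the acyl group of ring A sits on O4 of ring B, and the acyl group of ring B on O4 of ring C, which ends in a methyl ester. There is no stereocenter. The rings differ only in their oxygen substituents. Ring A has a free C2 hydroxyl and a C4 methoxyl. Ring B has a C2 methoxyl and an acylated C4 oxygen. Ring C has a free C2 hydroxyl, chelated to its methyl ester, and an acylated C4 oxygen. Both depside links are aryl esters of di-ortho-substituted benzoic acids: they are hard to form because of hindrance, yet once formed they are cleaved by hydroxide, alkoxides and nucleophilic amines. The ring B carboxyl therefore has to be unmasked without such reagents, and the ring C methyl ester must survive to the end. The difficulty is one of differentiation. Rings A and C have the pattern that direct chemistry on an orsellinate gives, because the unchelated 4-OH reacts first. Ring B has the reverse pattern: its C2 oxygen alone is methylated and its C4 oxygen must be free for acylation. The synthesis rests on this feature. In the open-chain tetraketide that folds into ring B, the carbon that becomes ring carbon C2 can carry its methoxy group as an enol ether while the carbon that becomes C4 stays a ketone, so the pattern is written into the chain before the ring exists.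

## Retrosynthetic reasoning

**Target 18 to benzyl ether 17.** The last bond cut is the O–benzyl bond on the C2 oxygen of ring A. Ring A must be activated as an acyl donor, and an ortho-hydroxy acid cannot be activated cleanly, so this oxygen needs a mask. A benzyl ether leaves by hydrogenolysis under neutral conditions that neither aryl ester nor the methyl ester feels.

**17 to acid 15 and methyl orsellinate 9.** The ester bond between the ring B carbonyl and O4 of ring C is cut. Ring C is then 9 itself, which already has the methyl ester, the methyl group and both oxygens. The forward reaction must activate the hindered acid 15 (as acid chloride 16) and acylate only the unchelated 4-OH of 9. Cutting here rather than building ring C saves every step that a ring C synthesis would cost.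

**15 to allyl ester 14, then to phenol 8 and acid 12.** The ring B carboxyl is carried as an allyl ester, because it must be set free in the presence of an aryl ester and palladium-catalysed allyl transfer needs neither hydroxide nor an alkoxide. The A–B ester is then cut to 8 and 12 (used as acid chloride 13). This ester is made before the B–C ester because 8 has a single hydroxyl and a silent carboxyl, so no further protection is needed. The reverse order would require a protecting group on O4 of ring B.

**12 to 11, 10 and 9.** Ring A comes from the same 9 by functional-group changes only: methylation of the 4-OH, benzylation of the 2-OH, and hydrolysis of the hindered methyl ester. The hydrolysis needs strong base and is placed here, before any aryl ester exists.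

**8 to open-chain enol ether 6 (key disconnection).** The bond between ring carbons C1 and C6 of ring B is cut; this is the C2–C7 bond of the octenoate chain. What is gained is the oxygen pattern of ring B without any selective alkylation: the C3 methoxy group of 6 becomes the C2 methoxyl and the C5 ketone becomes the free C4 hydroxyl. The forward reaction is an intramolecular aldol addition of the extended enolate (nucleophilic at C2) to the C7 ketone, followed by dehydration through adduct 7. It has to win over Claisen closure and lactonization at the ester.

**6 to 5 and 4.** The chain is cut at C6–C7 and then at C4–C5. Both bonds are made by acylation with a Weinreb-type acetyl donor: first of the dienolate of 4 at its γ-carbon, then of the dianion of 5 at its terminal carbon. A single four-carbon acyl unit with a ketal-masked ketone would make the chain in one bond formation. It was not chosen because its unmasking needs aqueous acid next to an enol ether that must not be hydrolysed. Two acetylations need no protecting group and no acid.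

**4 to 1 and 2.** The enol ether C–O bond is cut. Allyl acetoacetate 1 and orthoester 2 give 4 by ketalization and loss of one alkoxy group, so the allyl ester and the methoxy group are both in place from the first step.

## Alternatives that were turned down

**Alternative 1:** Ring C is disconnected across its C2–C3 and C1–C6 bonds into a 2-pyranone and an alkyne. In the forward direction the pyranyl ester A1 of the ring A–ring B acid would be heated with the borylated propiolate A2. Cycloaddition across C3 and C6 of the pyranone and decarboxylative cycloreversion would give the ring C boronate A3, which would then be oxidised to the C2 phenol and debenzylated.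
- For it: the two oxygens of ring C are told apart by construction, one arriving acylated and the other as boron. No selective acylation of a dihydroxybenzoate is needed. On this point it is stronger than the chosen route, which relies on chelation of the 2-OH of 9.
- Against it: the ring it builds is the one that can be bought as 9. Pyranone–alkyne cycloadditions need high temperature, and A1 is an enol ester and thus an acyl donor that would have to survive this with two further aryl esters. The unsymmetrical alkyne must add in one orientation. The aryl–boron bond must be oxidised without the basic peroxide that would cleave the depside links.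
- Comparison: the riskiest step would be fed with the most valuable intermediate and followed by two more steps. The chosen strategy puts its one ring construction early, on a twelve-carbon fragment, and spends it on the only ring whose pattern cannot be bought.

**Alternative 2:** Ring A is disconnected into the diazo enone A4 and the ynol ether A5. Irradiation would trigger Wolff rearrangement to a vinylketene, [2+2] addition of A5, four-electron opening of the cyclobutenone and six-electron closure. The product A6 is the same compound as 10.
- For it: one operation assembles a tetrasubstituted arene with hydroxyl and methoxyl placed by the mechanism. In regiochemical certainty it equals what the chosen strategy does for ring B, and for ring A it is in principle cleaner than a selective alkylation.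
- Against it: ring A has exactly the pattern that monomethylation of 9 gives in one step. The benzannulation would replace that step by the preparation of A4 (diazo transfer on a functionalised enone), the handling of the volatile and unstable A5, and a photochemical step.
- Comparison: it leaves the real problem, the ring B pattern, unsolved. The chosen strategy uses de novo ring synthesis where direct substitution fails and takes ring A from 9 by one methylation.

**Alternative 3:** Ring B is disconnected across C1–C2 and C5–C6 into the 1,1-dimethoxy-3-silyloxy diene A7 and the but-2-ynoate ester A8 of ring C. Cycloaddition, elimination of one alkoxy group and desilylation would give the ring B–ring C didepside A9 directly.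
- For it: as in the chosen route, the ring B oxygens are differentiated by construction. In addition the B–C ester is made while its acyl group is still an unhindered butynoyl unit. On this point it is stronger, because the chosen route must esterify a di-ortho-substituted acid in step 10.
- Against it: a β-methyl ynoate is a sluggish dienophile. A7 is a ketene acetal and so a strong nucleophile and an acid-sensitive one; it can attack the aryl ester of A8 or be consumed by its free chelated phenol, which would then need protection. A7 must also be made and handled dry. A9 has two free phenols, so the final acylation with ring A again depends on chelation.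
- Comparison: the ring-forming event is an intermolecular reaction between mismatched partners. The chosen strategy closes ring B by an intramolecular reaction of one anion, with no other ester present, and accepts one hindered but standard depside esterification in exchange.

Key step: step 4

Remark: 6 is drawn as its triketo tautomer but should exist mainly as enol forms of the 5,7-dione, which does not change its chemistry. Chain atoms of 4–6 are numbered from the ester carbon (C1) to C8, and ring atoms from the carboxyl-bearing carbon (C1).

## Route

Step 1
Reactants: 1 allyl acetoacetate; 2 trimethyl orthoformate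
Product: 4 allyl (E)-3-methoxybut-2-enoate, via dimethyl ketal 3 (not isolated)
Conditions: H2SO4 (cat.), neat, rt; then distillation at reduced pressure
Reagents that add atoms: none
Why: Acid-catalysed ketalization of the ketone by the orthoester gives 3, which loses methanol on distillation to the conjugated enol ether; the (E)-isomer, with methoxy trans to the ester, is the thermodynamic product of this known enol etherification of acetoacetates. No alcohol is used as solvent, so exchange of the allyl ester should stay minor.

Step 2
Reactants: 4 allyl (E)-3-methoxybut-2-enoate
Product: 5 allyl (E)-3-methoxy-5-oxohex-2-enoate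
Conditions: LiN(iPr)2, THF, −78 °C; MeC(O)N(OMe)Me, −78 to −20 °C; AcOH, −78 °C
Reagents that add atoms: N-methoxy-N-methylacetamide, CC(=O)N(C)OC
Why: Kinetic deprotonation of the γ-methyl group gives the extended enolate, and β-alkoxy dienolates of this kind react with carbonyl electrophiles at the γ-carbon (vinylogous Claisen-type acylation). The chelated tetrahedral adduct of the Weinreb ketone synthesis holds until the cold acid quench, so the more acidic product never meets unreacted enolate.

Step 3
Reactants: 5 allyl (E)-3-methoxy-5-oxohex-2-enoate
Product: 6 allyl (E)-3-methoxy-5,7-dioxooct-2-enoate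
Conditions: LiN(iPr)2 (2.2 equiv), THF, −78 to −40 °C; MeC(O)N(OMe)Me, −78 to −20 °C; AcOH, −78 °C
Reagents that add atoms: N-methoxy-N-methylacetamide, CC(=O)N(C)OC
Why: The first equivalent of base removes a C4 proton and the second a proton of the terminal methyl group; the dianion reacts at its less stabilised C6 terminus, as dianions of β-dicarbonyl compounds do. The Weinreb adduct again prevents a second addition, so the C6–C7 bond forms with no protecting group on the chain and no acid near the enol ether.

Step 4
Reactants: 6 allyl (E)-3-methoxy-5,7-dioxooct-2-enoate
Product: 8 allyl 4-hydroxy-2-methoxy-6-methylbenzoate, via cyclic aldol adduct 7 (not isolated)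
Conditions: Cs2CO3 (2 equiv), MeCN, 0 °C to rt; then 1 M HCl (aq), rt
Reagents that add atoms: none
Why: Cs2CO3 deprotonates 6 reversibly; the C6 position of the dione is the most acidic, but proton exchange also gives the C4 anion, which is delocalised onto the C5 oxygen and through C3=C2 onto the ester and is nucleophilic at C2. C2 adds to the free C7 ketone of this anion and forms the chain C2–C7 bond (ring B C1–C6) in a 6-(enolendo)-exo-trig closure to adduct 7. E1cB loss of the tertiary hydroxyl and enolization of the C5 ketone, completed by the acid treatment, give arene 8 and make the sequence irreversible. The closest known reaction type is the base-mediated aldol aromatization of 3,5,7-triketo esters and of their dioxinone- or enol-ether-masked forms to resorcylates. No stereocenter is set: the two sp3 centres of 7 form without control and are erased on aromatization, and the C2=C3 geometry of 6 is lost in the anion. The selectivity needed is aldol closure (C2 to C7) over Claisen closure (C6 to C1) and lactonization (O5 to C1); the C3 methoxy group secures it, because it makes the ester a vinylogous carbonate whose carbonyl is part of the delocalised anion and is therefore a poor electrophile, while it raises the nucleophilicity of C2. The same methoxy group ends as the C2 methoxyl and the C5 carbonyl as the free C4 hydroxyl, so the two oxygens of ring B are distinguished without selective alkylation. An aprotic solvent is used so that the allyl ester cannot be exchanged.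

Step 5
Reactants: 9 methyl 2,4-dihydroxy-6-methylbenzoate
Product: 10 methyl 2-hydroxy-4-methoxy-6-methylbenzoate
Conditions: MeI (1.05 equiv), K2CO3, acetone, reflux
Reagents that add atoms: iodomethane, CI
Why: The 4-OH is the more acidic and unhindered phenol, while the 2-OH is held in a hydrogen bond to the ester carbonyl, so one equivalent of MeI under Williamson conditions should alkylate O4 only.

Step 6
Reactants: 10 methyl 2-hydroxy-4-methoxy-6-methylbenzoate
Product: 11 methyl 2-(benzyloxy)-4-methoxy-6-methylbenzoate
Conditions: BnBr, K2CO3, DMF, 60 °C
Reagents that add atoms: benzyl bromide, BrCc1ccccc1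
Why: With O4 capped, the chelated 2-OH is benzylated under more forcing Williamson conditions (polar aprotic solvent, heat).

Step 7
Reactants: 11 methyl 2-(benzyloxy)-4-methoxy-6-methylbenzoate
Product: 12 2-(benzyloxy)-4-methoxy-6-methylbenzoic acid
Conditions: KOH, DMSO/H2O, 90 °C; then HCl (aq)
Reagents that add atoms: potassium hydroxide, [K+].[OH-]
Why: Saponification of a di-ortho-substituted benzoate needs hot KOH in aqueous DMSO; this is acceptable here because no aryl ester is present yet and the benzyl and methyl ethers are inert to base.

Step 8
Reactants: 12 2-(benzyloxy)-4-methoxy-6-methylbenzoic acid; 8 allyl 4-hydroxy-2-methoxy-6-methylbenzoate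
Product: 14 allyl 4-{[2-(benzyloxy)-4-methoxy-6-methylbenzoyl]oxy}-2-methoxy-6-methylbenzoate, via ring A acid chloride 13 (not isolated)
Conditions: (COCl)2, DMF (cat.), CH2Cl2, 0 °C to rt, evaporate; then 8, Et3N, DMAP (cat.), CH2Cl2, 0 °C to rt
Reagents that add atoms: oxalyl chloride, O=C(Cl)C(Cl)=O (it supplies only the chlorine of 13; none of its atoms remains in 14)
Why: Vilsmeier-catalysed formation of acid chloride 13 is followed by DMAP-catalysed acylation of the only hydroxyl of 8, which is acidic and nucleophilic because it is para to the ester. The acid chloride overcomes the hindrance of the di-ortho-substituted acyl group.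

Step 9
Reactants: 14 allyl 4-{[2-(benzyloxy)-4-methoxy-6-methylbenzoyl]oxy}-2-methoxy-6-methylbenzoate
Product: 15 4-{[2-(benzyloxy)-4-methoxy-6-methylbenzoyl]oxy}-2-methoxy-6-methylbenzoic acid
Conditions: Pd(PPh3)4 (5 mol %), PhNHMe, THF, rt
Reagents that add atoms: none
Why: Zerovalent palladium ionises the allyl ester to a π-allyl complex and the carboxylate (Tsuji–Trost deallylation), and N-methylaniline takes up the allyl group. This weakly nucleophilic amine is chosen over a secondary aliphatic amine so that the aryl ester is not aminolysed; the benzyl and methyl ethers are untouched.

Step 10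
Reactants: 15 4-{[2-(benzyloxy)-4-methoxy-6-methylbenzoyl]oxy}-2-methoxy-6-methylbenzoic acid; 9 methyl 2,4-dihydroxy-6-methylbenzoate
Product: 17 methyl 4-[(4-{[2-(benzyloxy)-4-methoxy-6-methylbenzoyl]oxy}-2-methoxy-6-methylbenzoyl)oxy]-2-hydroxy-6-methylbenzoate, via acid chloride 16 (not isolated)
Conditions: (COCl)2, DMF (cat.), CH2Cl2, 0 °C to rt, evaporate; then 9 (1.2 equiv), Et3N, DMAP (cat.), CH2Cl2, 0 °C to rt
Reagents that add atoms: oxalyl chloride, O=C(Cl)C(Cl)=O (it supplies only the chlorine of 16; none of its atoms remains in 17)
Why: Acid chloride 16 forms under conditions that leave the internal aryl ester alone. Of the two hydroxyls of 9 the 4-OH is the more acidic and is not chelated, so it should be acylated selectively; the hindered acyl group disfavours a second acylation at the chelated 2-OH.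

Step 11
Reactants: 17 methyl 4-[(4-{[2-(benzyloxy)-4-methoxy-6-methylbenzoyl]oxy}-2-methoxy-6-methylbenzoyl)oxy]-2-hydroxy-6-methylbenzoate
Product: 18 methyl 2-hydroxy-4-({4-[(2-hydroxy-4-methoxy-6-methylbenzoyl)oxy]-2-methoxy-6-methylbenzoyl}oxy)-6-methylbenzoate (target)
Conditions: H2 (1 atm), 10% Pd/C, EtOAc, rt
Reagents that add atoms: none
Why: Hydrogenolysis of the benzyl aryl ether over Pd/C is neutral; the aryl esters, the methyl ester and the methyl ethers are stable to it and no other reducible group is present.

## Compound list

1 | allyl acetoacetate (prop-2-en-1-yl 3-oxobutanoate) | CC(=O)CC(=O)OCC=C | starting material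
2 | trimethyl orthoformate | COC(OC)OC | starting material
3 | allyl 3,3-dimethoxybutanoate | CC(OC)(OC)CC(=O)OCC=C | intermediate (not isolated)
4 | allyl (E)-3-methoxybut-2-enoate | CO/C(C)=C/C(=O)OCC=C | intermediate
5 | allyl (E)-3-methoxy-5-oxohex-2-enoate | CC(=O)C\C(OC)=C/C(=O)OCC=C | intermediate
6 | allyl (E)-3-methoxy-5,7-dioxooct-2-enoate | CC(=O)CC(=O)C\C(OC)=C/C(=O)OCC=C | intermediate
7 | allyl 6-hydroxy-2-methoxy-6-methyl-4-oxocyclohex-2-ene-1-carboxylate (mixture of diastereomers, both centres lost in 8) | C=CCOC(=O)C1C(OC)=CC(=O)CC1(C)O | intermediate (not isolated)
8 | allyl 4-hydroxy-2-methoxy-6-methylbenzoate | COc1cc(O)cc(C)c1C(=O)OCC=C | intermediate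
9 | methyl 2,4-dihydroxy-6-methylbenzoate (methyl orsellinate) | COC(=O)c1c(C)cc(O)cc1O | starting material
10 | methyl 2-hydroxy-4-methoxy-6-methylbenzoate | COC(=O)c1c(C)cc(OC)cc1O | intermediate
11 | methyl 2-(benzyloxy)-4-methoxy-6-methylbenzoate | COC(=O)c1c(C)cc(OC)cc1OCc1ccccc1 | intermediate
12 | 2-(benzyloxy)-4-methoxy-6-methylbenzoic acid | OC(=O)c1c(C)cc(OC)cc1OCc1ccccc1 | intermediate
13 | 2-(benzyloxy)-4-methoxy-6-methylbenzoyl chloride | ClC(=O)c1c(C)cc(OC)cc1OCc1ccccc1 | intermediate (not isolated)
14 | allyl 4-{[2-(benzyloxy)-4-methoxy-6-methylbenzoyl]oxy}-2-methoxy-6-methylbenzoate | C=CCOC(=O)c1c(C)cc(OC(=O)c2c(C)cc(OC)cc2OCc2ccccc2)cc1OC | intermediate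
15 | 4-{[2-(benzyloxy)-4-methoxy-6-methylbenzoyl]oxy}-2-methoxy-6-methylbenzoic acid | OC(=O)c1c(C)cc(OC(=O)c2c(C)cc(OC)cc2OCc2ccccc2)cc1OC | intermediate
16 | 4-{[2-(benzyloxy)-4-methoxy-6-methylbenzoyl]oxy}-2-methoxy-6-methylbenzoyl chloride | ClC(=O)c1c(C)cc(OC(=O)c2c(C)cc(OC)cc2OCc2ccccc2)cc1OC | intermediate (not isolated)
17 | methyl 4-[(4-{[2-(benzyloxy)-4-methoxy-6-methylbenzoyl]oxy}-2-methoxy-6-methylbenzoyl)oxy]-2-hydroxy-6-methylbenzoate | COC(=O)c1c(C)cc(OC(=O)c2c(C)cc(OC(=O)c3c(C)cc(OC)cc3OCc3ccccc3)cc2OC)cc1O | intermediate
18 | methyl 2-hydroxy-4-({4-[(2-hydroxy-4-methoxy-6-methylbenzoyl)oxy]-2-methoxy-6-methylbenzoyl}oxy)-6-methylbenzoate | COC(=O)c1c(C)cc(OC(=O)c2c(C)cc(OC(=O)c3c(C)cc(OC)cc3O)cc2OC)cc1O | target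

## Step count and least certain steps

Total: 11 steps. Longest linear sequence: 8 steps (steps 1, 2, 3, 4, 8, 9, 10, 11); steps 5–7 are the ring A branch.

**Step 4 (key step).** The most likely failures are diversion of the chain into lactonization (the C5 enol oxygen closing on the ester with loss of the allyloxy group), and stalling because the anion rests as the C6-deprotonated diketonate, in which C7 is not electrophilic and C2 not nucleophilic. Cleavage of the 1,3-dione by adventitious hydroxide is a further risk. The fallback turns the lactonization into the route. Compound 6 is closed on purpose (DBU, toluene, 80 °C) to 4-methoxy-6-(2-oxopropyl)-2H-pyran-2-one F1. F1 is then heated with Mg(OCH2CH=CH2)2 in allyl alcohol (made from Mg turnings and allyl alcohol). The alkoxide opens the lactone at its carbonyl and regenerates the chain of 6 as a magnesium chelate; the divalent cation holds C2 and the C7 carbonyl together, and aldol closure with dehydration should follow. After acidic work-up the fallback comes back to the route at 8.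

**Step 3.** The second deprotonation may be incomplete, or proton transfer may return the unreactive monoanion, so that 5 is recovered. Acylation at oxygen or at C4, and anionic closure to a pyranone on warming, are also possible. The fallback brings in C5–C8 as one ketal-masked unit. It sets out from 4. The dienolate of 4 (LiN(iPr)2, THF, −78 °C) is acylated with N-methoxy-N-methyl-2-(2-methyl-1,3-dioxolan-2-yl)acetamide F2, itself made from commercial ethyl 2-(2-methyl-1,3-dioxolan-2-yl)acetate with MeNHOMe·HCl and iPrMgCl. This gives allyl (E)-3-methoxy-6-(2-methyl-1,3-dioxolan-2-yl)-5-oxohex-2-enoate F3 by a single monoanion acylation. Mild ketal hydrolysis (pyridinium p-toluenesulfonate, wet acetone) then comes back to the route at 6. It is the second choice because that unmasking exposes the enol ether to acid.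

**Step 10.** Acylation by the hindered acid chloride may be slow enough for reaction at the chelated 2-OH, acyl migration between the two oxygens of ring C, or exchange at the existing A–B ester to compete. The fallback replaces reliance on chelation by a protecting group. It sets out from 9.
- Selective O4 allylation (allyl bromide, K2CO3, acetone) gives methyl 4-(allyloxy)-2-hydroxy-6-methylbenzoate F4.
- Benzylation (BnBr, K2CO3, DMF) gives methyl 4-(allyloxy)-2-(benzyloxy)-6-methylbenzoate F5.
- Removal of the allyl ether (Pd(PPh3)4, morpholine, THF; no aryl ester is present) gives methyl 2-(benzyloxy)-4-hydroxy-6-methylbenzoate F6.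
- Acylation of F6 with acid chloride 16 under the conditions of step 10 gives methyl 2-(benzyloxy)-4-[(4-{[2-(benzyloxy)-4-methoxy-6-methylbenzoyl]oxy}-2-methoxy-6-methylbenzoyl)oxy]-6-methylbenzoate F7.
- Hydrogenolysis (H2, Pd/C, EtOAc) removes both benzyl groups and comes back to the route at 18.

## Further compounds

F1 | step 4 | 4-methoxy-6-(2-oxopropyl)-2H-pyran-2-one | COC1=CC(=O)OC(CC(C)=O)=C1
F2 | step 3 | N-methoxy-N-methyl-2-(2-methyl-1,3-dioxolan-2-yl)acetamide | CON(C)C(=O)CC1(C)OCCO1
F3 | step 3 | allyl (E)-3-methoxy-6-(2-methyl-1,3-dioxolan-2-yl)-5-oxohex-2-enoate | CC1(CC(=O)C\C(OC)=C/C(=O)OCC=C)OCCO1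
F4 | step 10 | methyl 4-(allyloxy)-2-hydroxy-6-methylbenzoate | COC(=O)c1c(C)cc(OCC=C)cc1O
F5 | step 10 | methyl 4-(allyloxy)-2-(benzyloxy)-6-methylbenzoate | COC(=O)c1c(C)cc(OCC=C)cc1OCc1ccccc1
F6 | step 10 | methyl 2-(benzyloxy)-4-hydroxy-6-methylbenzoate | COC(=O)c1c(C)cc(O)cc1OCc1ccccc1
F7 | step 10 | methyl 2-(benzyloxy)-4-[(4-{[2-(benzyloxy)-4-methoxy-6-methylbenzoyl]oxy}-2-methoxy-6-methylbenzoyl)oxy]-6-methylbenzoate | COC(=O)c1c(C)cc(OC(=O)c2c(C)cc(OC(=O)c3c(C)cc(OC)cc3OCc3ccccc3)cc2OC)cc1OCc1ccccc1
A1 | alternative 1 | 6-methyl-2-oxo-2H-pyran-4-yl 4-{[2-(benzyloxy)-4-methoxy-6-methylbenzoyl]oxy}-2-methoxy-6-methylbenzoate | CC1=CC(OC(=O)c2c(C)cc(OC(=O)c3c(C)cc(OC)cc3OCc3ccccc3)cc2OC)=CC(=O)O1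
A2 | alternative 1 | methyl 3-(4,4,5,5-tetramethyl-1,3,2-dioxaborolan-2-yl)prop-2-ynoate | COC(=O)C#CB1OC(C)(C)C(C)(C)O1
A3 | alternative 1 | methyl 4-[(4-{[2-(benzyloxy)-4-methoxy-6-methylbenzoyl]oxy}-2-methoxy-6-methylbenzoyl)oxy]-2-methyl-6-(4,4,5,5-tetramethyl-1,3,2-dioxaborolan-2-yl)benzoate | COC(=O)c1c(C)cc(OC(=O)c2c(C)cc(OC(=O)c3c(C)cc(OC)cc3OCc3ccccc3)cc2OC)cc1B1OC(C)(C)C(C)(C)O1
A4 | alternative 2 | methyl (E)-5-diazo-3-methyl-4-oxopent-2-enoate | COC(=O)/C=C(\C)C(=O)C=[N+]=[N-]
A5 | alternative 2 | methoxyethyne | COC#C
A6 | alternative 2 | methyl 2-hydroxy-4-methoxy-6-methylbenzoate | COC(=O)c1c(C)cc(OC)cc1O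
A7 | alternative 3 | 1,1-dimethoxy-3-[(trimethylsilyl)oxy]buta-1,3-diene | COC(OC)=CC(=C)O[Si](C)(C)C
A8 | alternative 3 | methyl 4-(but-2-ynoyloxy)-2-hydroxy-6-methylbenzoate | COC(=O)c1c(C)cc(OC(=O)C#CC)cc1O
A9 | alternative 3 | methyl 2-hydroxy-4-[(4-hydroxy-2-methoxy-6-methylbenzoyl)oxy]-6-methylbenzoate | COC(=O)c1c(C)cc(OC(=O)c2c(C)cc(O)cc2OC)cc1O
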